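Numbering (1H-isochromen-8-one): C1H2, O2, C3 (acid chain), C4, C4a, C5, C6 (acyloxy), C7 (methyl), C8 (ketone), C8a. Ring A is the carbocycle C4a–C5–C6–C7–C8–C8a and ring B is the pyran.
Enabling feature: in ring A, C6(O)–C7(CH3)–C8(=O) is a cis β-oxy-α-methyl ketone, an aldol unit. Its ketone sits on C8a and its carbinol carbon reaches C4a through C5, so ring A opens at C6–C7 to a vinyl ketone and an aldehyde on neighbouring carbons of ring B.
Retrosynthetic cuts, in order: aryl ester O–C(=O)Ar; C6–C7 (reductive aldol); C7–C8 (vinyl onto a C8 aldehyde); C4a–C5 (B-alkyl Suzuki); C8a–C8 with C4a–Br (bromoformylation); O2–C3 (cyclodehydration); C3–C4 (Claisen).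
Forward: ring B is made first as a 2,3-dihydro-4H-pyran-4-one. It is then converted into a 2H-pyran carrying every carbon of ring A. Ring A closes second, and the orsellinate is attached last.
Stereochemistry: both centres arise in the closure of ring A. The cis relation comes from a (Z)-copper enolate in a copper-bridged transition state, and the 6R,7R sense from the chiral bisphosphine on copper.
Key step: step 11

Assumption: it cannot be safely predicted which antipode of the bisphosphine gives the 6R,7R series on this substrate. (R)-DTBM-SEGPHOS is written, and its mirror image would be taken if the aldol fell into the 6S,7S series.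
Assumption: the monocyclic 2H-pyrans 12 and 15–19 are expected to stay ring-closed. O2 is conjugated through C3=C4–C4a=C8a with the C8 carbonyl (a doubly vinylogous ester), and the open dienone would be a crowded α-methylene carbonyl compound.
Assumption: 13 is taken as purchasable; it is also available in one operation from THF, BuLi and TBSCl.

Step 1
Reactants: 1 succinic anhydride; 2 2-(trimethylsilyl)ethanol
Product: 3 4-oxo-4-[2-(trimethylsilyl)ethoxy]butanoic acid
Conditions: DMAP (10 mol %), Et3N, CH2Cl2, rt; dilute acid work-up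
Reagents that add atoms: none
Why: DMAP-catalysed alcoholysis of a cyclic anhydride should stop at the half ester, because the carboxylate that forms is no longer an acylating agent.

Step 2
Reactants: 4 4-hydroxybutan-2-one
Product: 5 4-(tert-butyldimethylsilyloxy)butan-2-one
Conditions: TBSCl, imidazole, CH2Cl2, 0 °C to rt
Reagents that add atoms: tert-butyldimethylsilyl chloride, CC(C)(C)[Si](C)(C)Cl
Why: This is an imidazole-promoted silylation of a primary alcohol, and the weak base should not cause β-elimination to methyl vinyl ketone.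

Step 3
Reactants: 3 4-oxo-4-[2-(trimethylsilyl)ethoxy]butanoic acid; 5 4-(tert-butyldimethylsilyloxy)butan-2-one
Product: 8 2-(trimethylsilyl)ethyl 8-(tert-butyldimethylsilyloxy)-4,6-dioxooctanoate, via acid chloride 6 (not isolated), via lithium enolate 7 (not isolated)
Conditions: 3, (COCl)2, DMF (cat.), CH2Cl2, 0 °C to rt, evaporate; 5 (2.1 equiv), LiN(iPr)2 (2.1 equiv), THF, −78 °C; add 6, −78 °C; 1 M HCl
Reagents that add atoms: none
Why: In this crossed Claisen C-acylation (forming C3–C4), kinetic deprotonation at the methyl group gives 7, which attacks the acid chloride far faster than the ester at −78 °C, and the second equivalent of enolate removes the acidic proton of the new 1,3-diketone so that it is not acylated again.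

Step 4
Reactants: 8 2-(trimethylsilyl)ethyl 8-(tert-butyldimethylsilyloxy)-4,6-dioxooctanoate
Product: 10 2-(trimethylsilyl)ethyl 3-(4-oxo-5,6-dihydro-4H-pyran-2-yl)propanoate, via hydroxy diketone 9 (not isolated)
Conditions: TsOH·H2O (0.3 equiv), MeCN–H2O 20:1, rt to 40 °C
Reagents that add atoms: none
Why: Acidic desilylation followed by cyclodehydration of a δ-hydroxy-β-diketone is the classical route to 2,3-dihydro-4H-pyran-4-ones; only the six-membered hemiketal at the distal carbonyl can form, and loss of water gives the vinylogous ester that sets O2–C3 and C3=C4.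

Step 5
Reactants: 10 2-(trimethylsilyl)ethyl 3-(4-oxo-5,6-dihydro-4H-pyran-2-yl)propanoate
Product: 12 2-(trimethylsilyl)ethyl 3-(4-bromo-3-formyl-2H-pyran-6-yl)propanoate, via iminium bromide 11 (not isolated)
Conditions: PBr3 (2.7 equiv), DMF (3 equiv), CHCl3, 0 °C to rt; poured into ice water, rapid extraction
Reagents that add atoms: N,N-dimethylformamide, CN(C)C=O; phosphorus tribromide, BrP(Br)Br; water, O
Why: This is the Vilsmeier–Haack–Arnold bromoformylation used to turn chroman-4-ones into 4-halo-2H-chromene-3-carbaldehydes: the ketone becomes a 4-bromo dienol ether that is formylated at its terminal carbon (C8a), the site at which conjugated dienol ethers are known to react, and ring B fixes the geometry of the tetrasubstituted C4a=C8a alkene.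

Step 6
Reactants: 12 2-(trimethylsilyl)ethyl 3-(4-bromo-3-formyl-2H-pyran-6-yl)propanoate; 13 tert-butyldimethyl(vinyloxy)silane
Product: 15 2-(trimethylsilyl)ethyl 3-{4-[2-(tert-butyldimethylsilyloxy)ethyl]-3-formyl-2H-pyran-6-yl}propanoate, via B-alkyl borane 14 (not isolated)
Conditions: 13 (1.6 equiv), 9-BBN-H (1.5 equiv), THF, 0 °C to rt; then 12, PdCl2(dppf) (5 mol %), K3PO4 (3 M aq., 3 equiv), DMF, rt
Reagents that add atoms: none
Why: Hydroboration of the silyl vinyl ether places boron on the terminal carbon, and B-alkyl Suzuki–Miyaura coupling of such β-oxygenated alkylboranes with activated vinyl halides is established; the β-bromo enal adds quickly to zerovalent palladium, and the excess of 13 leaves no B–H to reduce the aldehyde.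

Step 7
Reactants: 15 2-(trimethylsilyl)ethyl 3-{4-[2-(tert-butyldimethylsilyloxy)ethyl]-3-formyl-2H-pyran-6-yl}propanoate
Product: 16 2-(trimethylsilyl)ethyl 3-{4-[2-(tert-butyldimethylsilyloxy)ethyl]-3-(1-hydroxyprop-2-en-1-yl)-2H-pyran-6-yl}propanoate (racemic at the carbinol carbon)
Conditions: CH2=CHMgBr (1.15 equiv), THF, −78 °C; pH 7 buffer; used crude
Reagents that add atoms: vinylmagnesium bromide, C=C[Mg]Br
Why: In this Grignard 1,2-addition the aldehyde reacts far faster than the primary ester at −78 °C; the new centre is erased in step 8, and the easily ionised doubly allylic alcohol is kept neutral and is not chromatographed.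

Step 8
Reactants: 16 2-(trimethylsilyl)ethyl 3-{4-[2-(tert-butyldimethylsilyloxy)ethyl]-3-(1-hydroxyprop-2-en-1-yl)-2H-pyran-6-yl}propanoate
Product: 17 2-(trimethylsilyl)ethyl 3-{3-acryloyl-4-[2-(tert-butyldimethylsilyloxy)ethyl]-2H-pyran-6-yl}propanoate
Conditions: MnO2 (activated, 20 equiv), CH2Cl2, rt
Reagents that add atoms: none
Why: MnO2 oxidation of a doubly allylic alcohol is neutral and heterogeneous, so the acid-labile carbinol, the silyl ether and the ester should all survive.

Step 9
Reactants: 17 2-(trimethylsilyl)ethyl 3-{3-acryloyl-4-[2-(tert-butyldimethylsilyloxy)ethyl]-2H-pyran-6-yl}propanoate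
Product: 18 2-(trimethylsilyl)ethyl 3-[3-acryloyl-4-(2-hydroxyethyl)-2H-pyran-6-yl]propanoate
Conditions: HF·pyridine, pyridine, THF, 0 °C to rt
Reagents that add atoms: none
Why: Pyridine-buffered HF cleaves primary TBS ethers while 2-(trimethylsilyl)ethyl esters persist, and oxa-Michael addition of the freed alcohol to the acryloyl group would need an eight-membered ring.

Step 10
Reactants: 18 2-(trimethylsilyl)ethyl 3-[3-acryloyl-4-(2-hydroxyethyl)-2H-pyran-6-yl]propanoate
Product: 19 2-(trimethylsilyl)ethyl 3-[3-acryloyl-4-(2-oxoethyl)-2H-pyran-6-yl]propanoate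
Conditions: Dess–Martin periodinane (1.2 equiv), pyridine (5 equiv), CH2Cl2, 0 °C; short pad of deactivated silica; used at once
Reagents that add atoms: none
Why: Dess–Martin oxidation is the usual route to β,γ-unsaturated aldehydes because it is fast at 0 °C, and with pyridine taking up the acetic acid there is neither base to shift the doubly activated C5 protons nor free acid to close the C6/C8 1,5-dicarbonyl unit to a pyrylium salt.

Step 11
Reactants: 19 2-(trimethylsilyl)ethyl 3-[3-acryloyl-4-(2-oxoethyl)-2H-pyran-6-yl]propanoate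
Product: 21 2-(trimethylsilyl)ethyl 3-[(6R,7R)-6-hydroxy-7-methyl-8-oxo-5,6,7,8-tetrahydro-1H-isochromen-3-yl]propanoate, via diethoxymethylsilyl ether 20 (not isolated)
Conditions: Cu(OAc)2·H2O (5 mol %), (R)-DTBM-SEGPHOS (5.5 mol %), (EtO)2MeSiH (1.2 equiv, slow addition), toluene (0.05 M), −40 °C, no alcohol additive; then pH 5 citrate buffer–THF, 0 °C
Reagents that add atoms: none
Why: The ligated hydride of monovalent copper, formed from Cu(OAc)2·H2O and the silane, delivers hydride to the unsubstituted terminus of the s-cis acryloyl group, which makes that carbon the C7 methyl and gives the (Z)-copper enolate; C7 then attacks the tethered aldehyde carbon C6, and the silane silylates the copper aldolate to 20, regenerating Cu–H and making the aldol irreversible. The closest known reaction type is the copper hydride-catalysed enantioselective reductive aldol cyclisation of enone– and enoate–carbonyl substrates, and the intermolecular acrylate–aldehyde version shows that aldehydes are tolerated as acceptors. Ring A closes in a 6-(enolendo)-exo-trig mode. With copper bridging both oxygens, ring closure forces the aldehyde oxygen and C5 to flank C8 about the forming bond, so the Z-methyl ends anti to C5 (equatorial) and the C6 oxygen gauche to C8 (axial), which is the cis relation; the bisphosphine on copper selects the enolate and aldehyde faces and so sets 6R and 7R. The step needs hydride delivery to the vinyl group only: C4a and C3 are fully substituted and deactivated by donation from O2, and the aldehyde is spared because hydrocupration of an unhindered vinyl ketone is faster and the silane is dosed slowly at low temperature. With no protic additive present, the enolate should cyclise before it can be protonated.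

Step 12
Reactants: 22 orsellinic acid (2,4-dihydroxy-6-methylbenzoic acid)
Product: 23 tert-butyldimethylsilyl 2,4-bis(tert-butyldimethylsilyloxy)-6-methylbenzoate
Conditions: TBSCl (3.6 equiv), imidazole (7 equiv), DMF, rt; cold rapid work-up (hexane)
Reagents that add atoms: tert-butyldimethylsilyl chloride, CC(C)(C)[Si](C)(C)Cl
Why: Exhaustive imidazole-promoted silylation at room temperature covers both phenols and the carboxyl group without heating the easily decarboxylated acid.

Step 13
Reactants: 23 tert-butyldimethylsilyl 2,4-bis(tert-butyldimethylsilyloxy)-6-methylbenzoate; 21 2-(trimethylsilyl)ethyl 3-[(6R,7R)-6-hydroxy-7-methyl-8-oxo-5,6,7,8-tetrahydro-1H-isochromen-3-yl]propanoate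
Product: 25 (6R,7R)-7-methyl-8-oxo-3-{3-oxo-3-[2-(trimethylsilyl)ethoxy]propyl}-5,6,7,8-tetrahydro-1H-isochromen-6-yl 2,4-bis(tert-butyldimethylsilyloxy)-6-methylbenzoate, via acid chloride 24 (not isolated)
Conditions: 23, (COCl)2 (1.2 equiv), DMF (cat.), CH2Cl2, 0 °C to rt, evaporation under high vacuum; then 21, pyridine (5 equiv), DMAP (0.2 equiv), CH2Cl2, 0 °C to rt
Reagents that add atoms: none
Why: Silyl esters are converted by oxalyl chloride/DMF into acid chlorides under neutral conditions, and DMAP-catalysed acylation with this electron-rich, readily ionised aroyl chloride leaves C6–O intact (configuration retained); only weak bases are present, and C7–H next to a doubly vinylogous ester carbonyl is poorly acidic, which should hold back β-elimination.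

Step 14
Reactants: 25 (6R,7R)-7-methyl-8-oxo-3-{3-oxo-3-[2-(trimethylsilyl)ethoxy]propyl}-5,6,7,8-tetrahydro-1H-isochromen-6-yl 2,4-bis(tert-butyldimethylsilyloxy)-6-methylbenzoate
Product: 26 3-[(6R,7R)-6-(2,4-dihydroxy-6-methylbenzoyl)oxy-7-methyl-8-oxo-5,6,7,8-tetrahydro-1H-isochromen-3-yl]propanoic acid (CNP0601844.1)
Conditions: Bu4NF (5 equiv), AcOH (5 equiv), THF, 0 °C to rt; pH 4–5 buffer
Reagents that add atoms: none
Why: Fluoride removes both aryl silyl ethers and triggers the β-silyl fragmentation of the silylethyl ester, while acetic acid keeps the medium from turning basic, so neither E1cB loss of the orsellinate (which would aromatise ring A) nor epimerisation at C7 is expected.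

Compound list
1 | succinic anhydride | O=C1CCC(=O)O1 | starting material
2 | 2-(trimethylsilyl)ethanol | C[Si](C)(C)CCO | starting material
3 | 4-oxo-4-[2-(trimethylsilyl)ethoxy]butanoic acid | OC(=O)CCC(=O)OCC[Si](C)(C)C | intermediate
4 | 4-hydroxybutan-2-one | CC(=O)CCO | starting material
5 | 4-(tert-butyldimethylsilyloxy)butan-2-one | CC(=O)CCO[Si](C)(C)C(C)(C)C | intermediate
6 | 2-(trimethylsilyl)ethyl 4-chloro-4-oxobutanoate | ClC(=O)CCC(=O)OCC[Si](C)(C)C | intermediate
7 | lithium 4-(tert-butyldimethylsilyloxy)but-1-en-2-olate | [Li]OC(=C)CCO[Si](C)(C)C(C)(C)C | intermediate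
8 | 2-(trimethylsilyl)ethyl 8-(tert-butyldimethylsilyloxy)-4,6-dioxooctanoate | C[Si](C)(C)CCOC(=O)CCC(=O)CC(=O)CCO[Si](C)(C)C(C)(C)C | intermediate
9 | 2-(trimethylsilyl)ethyl 8-hydroxy-4,6-dioxooctanoate | C[Si](C)(C)CCOC(=O)CCC(=O)CC(=O)CCO | intermediate
10 | 2-(trimethylsilyl)ethyl 3-(4-oxo-5,6-dihydro-4H-pyran-2-yl)propanoate | O=C1CCOC(CCC(=O)OCC[Si](C)(C)C)=C1 | intermediate
11 | (4-bromo-6-{3-oxo-3-[2-(trimethylsilyl)ethoxy]propyl}-2H-pyran-3-yl)methylidene(dimethyl)ammonium bromide | C[N+](C)=CC1=C(Br)C=C(CCC(=O)OCC[Si](C)(C)C)OC1.[Br-] | intermediate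
12 | 2-(trimethylsilyl)ethyl 3-(4-bromo-3-formyl-2H-pyran-6-yl)propanoate | O=CC1=C(Br)C=C(CCC(=O)OCC[Si](C)(C)C)OC1 | intermediate
13 | tert-butyldimethyl(vinyloxy)silane | C=CO[Si](C)(C)C(C)(C)C | starting material
14 | 9-[2-(tert-butyldimethylsilyloxy)ethyl]-9-borabicyclo[3.3.1]nonane | CC(C)(C)[Si](C)(C)OCCB1C2CCCC1CCC2 | intermediate
15 | 2-(trimethylsilyl)ethyl 3-{4-[2-(tert-butyldimethylsilyloxy)ethyl]-3-formyl-2H-pyran-6-yl}propanoate | O=CC1=C(CCO[Si](C)(C)C(C)(C)C)C=C(CCC(=O)OCC[Si](C)(C)C)OC1 | intermediate
16 | 2-(trimethylsilyl)ethyl 3-{4-[2-(tert-butyldimethylsilyloxy)ethyl]-3-(1-hydroxyprop-2-en-1-yl)-2H-pyran-6-yl}propanoate (racemic carbinol) | C=CC(O)C1=C(CCO[Si](C)(C)C(C)(C)C)C=C(CCC(=O)OCC[Si](C)(C)C)OC1 | intermediate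
17 | 2-(trimethylsilyl)ethyl 3-{3-acryloyl-4-[2-(tert-butyldimethylsilyloxy)ethyl]-2H-pyran-6-yl}propanoate | C=CC(=O)C1=C(CCO[Si](C)(C)C(C)(C)C)C=C(CCC(=O)OCC[Si](C)(C)C)OC1 | intermediate
18 | 2-(trimethylsilyl)ethyl 3-[3-acryloyl-4-(2-hydroxyethyl)-2H-pyran-6-yl]propanoate | C=CC(=O)C1=C(CCO)C=C(CCC(=O)OCC[Si](C)(C)C)OC1 | intermediate
19 | 2-(trimethylsilyl)ethyl 3-[3-acryloyl-4-(2-oxoethyl)-2H-pyran-6-yl]propanoate | C=CC(=O)C1=C(CC=O)C=C(CCC(=O)OCC[Si](C)(C)C)OC1 | intermediate
20 | 2-(trimethylsilyl)ethyl 3-{(6R,7R)-6-[diethoxy(methyl)silyl]oxy-7-methyl-8-oxo-5,6,7,8-tetrahydro-1H-isochromen-3-yl}propanoate | CCO[Si](C)(OCC)O[C@@H]1CC2=C(COC(CCC(=O)OCC[Si](C)(C)C)=C2)C(=O)[C@@H]1C | intermediate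
21 | 2-(trimethylsilyl)ethyl 3-[(6R,7R)-6-hydroxy-7-methyl-8-oxo-5,6,7,8-tetrahydro-1H-isochromen-3-yl]propanoate | O[C@@H]1CC2=C(COC(CCC(=O)OCC[Si](C)(C)C)=C2)C(=O)[C@@H]1C | intermediate
22 | orsellinic acid | Cc1cc(O)cc(O)c1C(=O)O | starting material
23 | tert-butyldimethylsilyl 2,4-bis(tert-butyldimethylsilyloxy)-6-methylbenzoate | Cc1cc(O[Si](C)(C)C(C)(C)C)cc(O[Si](C)(C)C(C)(C)C)c1C(=O)O[Si](C)(C)C(C)(C)C | intermediate
24 | 2,4-bis(tert-butyldimethylsilyloxy)-6-methylbenzoyl chloride | Cc1cc(O[Si](C)(C)C(C)(C)C)cc(O[Si](C)(C)C(C)(C)C)c1C(=O)Cl | intermediate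
25 | (6R,7R)-7-methyl-8-oxo-3-{3-oxo-3-[2-(trimethylsilyl)ethoxy]propyl}-5,6,7,8-tetrahydro-1H-isochromen-6-yl 2,4-bis(tert-butyldimethylsilyloxy)-6-methylbenzoate | Cc1cc(O[Si](C)(C)C(C)(C)C)cc(O[Si](C)(C)C(C)(C)C)c1C(=O)O[C@@H]1CC2=C(COC(CCC(=O)OCC[Si](C)(C)C)=C2)C(=O)[C@@H]1C | intermediate
26 | 3-[(6R,7R)-6-(2,4-dihydroxy-6-methylbenzoyl)oxy-7-methyl-8-oxo-5,6,7,8-tetrahydro-1H-isochromen-3-yl]propanoic acid | Cc1cc(O)cc(O)c1C(=O)O[C@@H]1CC2=C(COC(CCC(=O)O)=C2)C(=O)[C@@H]1C | target

Total step count: 14. Longest linear sequence: 12 (steps 1, 3–11, 13, 14).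

Steps most likely to fail

Risk 1, step 11. Three processes could spoil the one-flask reaction. The aldehyde may be reduced directly. A proton may transfer from the acidic C5 position to the enolate before ring closure. The ligand may also discriminate the faces poorly. The fallback separates hydride delivery from C–C bond formation. Setting out from 19, 1,4-hydrosilylation with Et3SiH catalysed by RhCl(PPh3)3 should give the (Z)-triethylsilyl enol ether aldehyde F1. A fluoride-initiated aldol catalysed by Cu(OTf)2, (R)-Tol-BINAP and Bu4N[Ph3SiF2] runs through the same kind of ligated, oxygen-bridging copper enolate, but with no hydride present. It should close ring A to the triethylsilyl-protected aldol F2. HF·pyridine then brings the route back at 21.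

Risk 2, step 10. During oxidation and work-up the new aldehyde may enolise towards the conjugated dienol. Under the acetic acid released by the oxidant, the C6/C8 dicarbonyl pair may also close to a pyrylium salt. The fallback carries C6 at the aldehyde level from the start and unmasks it without oxidant or protic acid. Setting out from 12, Negishi coupling with commercial (1,3-dioxolan-2-ylmethyl)zinc bromide (Pd(OAc)2, SPhos, THF, rt) should give the dioxolane aldehyde F3. Vinylmagnesium bromide at −78 °C then gives the dioxolane carbinol F4, and MnO2 gives the dioxolane vinyl ketone F5. Treatment with Et3SiOTf and 2,6-lutidine in CH2Cl2 at 0 °C followed by water, a weakly basic acetal cleavage, returns the route at 19.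

Risk 3, step 5. The electrophile may attack at C4 or at the side-chain methylene next to C3, or the vinylogous ester may break down in the strongly acidic medium. The fallback separates C–C bond formation from halogenation. Setting out from 10, condensation with tert-butoxybis(dimethylamino)methane (toluene, 80 °C, neutral) should give the (E)-enaminone F6. PBr3 in CH2Cl2 at 0 °C converts its carbonyl into the bromovinyl iminium salt 11, and cold aqueous hydrolysis returns the route at 12.

Further compounds
F1 | step 11 | 2-(trimethylsilyl)ethyl 3-{4-(2-oxoethyl)-3-[(Z)-1-(triethylsilyloxy)prop-1-en-1-yl]-2H-pyran-6-yl}propanoate | C/C=C(\O[Si](CC)(CC)CC)C1=C(CC=O)C=C(CCC(=O)OCC[Si](C)(C)C)OC1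
F2 | step 11 | 2-(trimethylsilyl)ethyl 3-[(6R,7R)-7-methyl-8-oxo-6-(triethylsilyloxy)-5,6,7,8-tetrahydro-1H-isochromen-3-yl]propanoate | CC[Si](CC)(CC)O[C@@H]1CC2=C(COC(CCC(=O)OCC[Si](C)(C)C)=C2)C(=O)[C@@H]1C
F3 | step 10 | 2-(trimethylsilyl)ethyl 3-[4-(1,3-dioxolan-2-ylmethyl)-3-formyl-2H-pyran-6-yl]propanoate | O=CC1=C(CC2OCCO2)C=C(CCC(=O)OCC[Si](C)(C)C)OC1
F4 | step 10 | 2-(trimethylsilyl)ethyl 3-[4-(1,3-dioxolan-2-ylmethyl)-3-(1-hydroxyprop-2-en-1-yl)-2H-pyran-6-yl]propanoate (racemic carbinol) | C=CC(O)C1=C(CC2OCCO2)C=C(CCC(=O)OCC[Si](C)(C)C)OC1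
F5 | step 10 | 2-(trimethylsilyl)ethyl 3-[3-acryloyl-4-(1,3-dioxolan-2-ylmethyl)-2H-pyran-6-yl]propanoate | C=CC(=O)C1=C(CC2OCCO2)C=C(CCC(=O)OCC[Si](C)(C)C)OC1
F6 | step 5 | 2-(trimethylsilyl)ethyl 3-[(5E)-5-(dimethylaminomethylidene)-4-oxo-5,6-dihydro-4H-pyran-2-yl]propanoate | CN(C)/C=C1\COC(CCC(=O)OCC[Si](C)(C)C)=CC1=O
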